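## Retrosynthetic overview

1. Target 30 ⇒ Felkin–Anh reduction of α-aryloxy ketone 29 (sets C7'') ⇒ SN2 etherification, with inversion at C8'', of phenol 22 with the (S)-lactate-derived α-tosyloxy ketone 28.
2. Phenol 22 ⇒ debenzylation of 2,5-diaryloxolane 21 ⇒ C7–aryl bond from 2-sulfonyloxolane 17 and arylzinc 20, made from Grignard reagent 19, through the oxocarbenium ion (sets C7).
3. 17 ⇒ lactol 16 ⇒ lactone 15 ⇒ trans α-methylation of lactone 13 (sets C8).
4. 13 ⇒ one-carbon homologation and oxidative lactonisation of the Evans syn-aldol adduct 4; the key C7'–C8' bond joins the boron enolate of imide 1 and aldehyde 2 (sets C7', C8').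
5. Ring order: the oxolane is the only ring built. It is closed as the γ-lactone in step 8 and carried through lactol and sulfone; the three benzene rings are bought intact.

Assumption: compounds 1, 2, 18 and 23 are purchased; Grignard reagent 19 is prepared once as a titrated THF stock solution and portions of it are used in steps 13 and 17. Locants are C7/C8 on the side of ring A (3,4-dimethoxyphenyl on the oxolane), C7'/C8' on the side of ring B (4-oxy-3-methoxyphenyl), and C7''/C8'' in the side chain carrying ring C.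

## Route

Step 1
Reactants: 1 (4S)-4-benzyl-3-propanoyl-1,3-oxazolidin-2-one; 2 4-(benzyloxy)-3-methoxybenzaldehyde
Product: 4 (4S)-4-benzyl-3-[(2S,3S)-3-[4-(benzyloxy)-3-methoxyphenyl]-3-hydroxy-2-methylpropanoyl]-1,3-oxazolidin-2-one, via dibutylboron Z-enolate 3 (not isolated)
Conditions: n-Bu2BOTf (1.2 eq), i-Pr2NEt (1.4 eq), CH2Cl2, 0 °C; then 2, −78 → 0 °C; work-up pH 7 buffer (NaH2PO4/Na2HPO4), MeOH, 30% H2O2, 0 °C
Reagents that add atoms: none
Why: Evans syn-aldol reaction, in which the Z-boron enolate reacts through a closed Zimmerman–Traxler chair on the face away from the auxiliary benzyl group and so sets C8' (2S) and C7' (3S) syn.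

Step 2
Reactants: 4 aldol adduct
Product: 5 (4S)-4-benzyl-3-[(2S,3S)-3-[4-(benzyloxy)-3-methoxyphenyl]-3-[(tert-butyldimethylsilyl)oxy]-2-methylpropanoyl]-1,3-oxazolidin-2-one
Conditions: TBSOTf (1.3 eq), 2,6-lutidine (2 eq), CH2Cl2, 0 °C
Reagents that add atoms: tert-butyldimethylsilyl trifluoromethanesulfonate, CC(C)(C)[Si](C)(C)OS(=O)(=O)C(F)(F)F
Why: Silyl ether protection of the benzylic alcohol blocks retro-aldol cleavage and leaves both stereocentres untouched.

Step 3
Reactants: 5 silyl ether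
Product: 6 (2R,3S)-3-[4-(benzyloxy)-3-methoxyphenyl]-3-[(tert-butyldimethylsilyl)oxy]-2-methylpropan-1-ol
Conditions: LiBH4 (2 eq), MeOH (2 eq), THF, 0 °C → rt
Reagents that add atoms: none
Why: Reductive cleavage of the N-acyl oxazolidinone at the exocyclic carbonyl gives the primary alcohol without touching the stereocentres (the descriptor at C8' changes by priority only).

Step 4
Reactants: 6 primary alcohol
Product: 7 (2S,3S)-3-[4-(benzyloxy)-3-methoxyphenyl]-3-[(tert-butyldimethylsilyl)oxy]-2-methylpropanal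
Conditions: Dess–Martin periodinane (1.3 eq), pyridine (3 eq), CH2Cl2, 0 °C → rt; used crude
Reagents that add atoms: none
Why: Dess–Martin oxidation under buffered, non-basic conditions gives the α-branched aldehyde without epimerisation.

Step 5
Reactants: 7 aldehyde
Product: 8 {[(1S,2R)-1-[4-(benzyloxy)-3-methoxyphenyl]-2-methylbut-3-en-1-yl]oxy}(tert-butyl)dimethylsilane
Conditions: Ph3PCH3Br (1.6 eq), KN(SiMe3)2 (1.5 eq), THF, 0 °C; then 7, −78 → 0 °C
Reagents that add atoms: methyltriphenylphosphonium bromide, C[P+](c1ccccc1)(c1ccccc1)c1ccccc1.[Br-]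
Why: Wittig methylenation with a salt-free, non-stabilised ylide at low temperature adds the carbon that becomes C7 and is faster than enolisation of the aldehyde.

Step 6
Reactants: 8 terminal alkene
Product: 10 (3R,4S)-4-[4-(benzyloxy)-3-methoxyphenyl]-4-[(tert-butyldimethylsilyl)oxy]-3-methylbutan-1-ol, via B-alkyl-9-BBN borane 9 (not isolated)
Conditions: 9-BBN-H (2 eq), THF, 0 °C → rt; then 3 M NaOH, 30% H2O2, 0 °C → rt
Reagents that add atoms: hydrogen peroxide, OO
Why: Hydroboration–oxidation of a monosubstituted alkene with 9-BBN is fully anti-Markovnikov and creates no new stereocentre.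

Step 7
Reactants: 10 silyl-protected alcohol
Product: 11 (1S,2R)-1-[4-(benzyloxy)-3-methoxyphenyl]-2-methylbutane-1,4-diol
Conditions: n-Bu4NF (1.5 eq), THF, rt
Reagents that add atoms: none
Why: Fluoride desilylation frees the benzylic alcohol under non-acidic conditions, so the electron-rich benzylic centre cannot ionise.

Step 8
Reactants: 11 1,4-diol
Product: 13 (4R,5S)-5-[4-(benzyloxy)-3-methoxyphenyl]-4-methyloxolan-2-one, via lactol 12 (not isolated)
Conditions: TEMPO (0.2 eq), PhI(OAc)2 (3 eq), CH2Cl2, rt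
Reagents that add atoms: none
Why: TEMPO-catalysed oxidative lactonisation oxidises the primary alcohol selectively, the hydroxy aldehyde closes to the lactol, and this is oxidised to the lactone with C7'–O retained, which gives the 4,5-cis ring.

Step 9
Reactants: 13 lactone
Product: 15 (3R,4R,5S)-5-[4-(benzyloxy)-3-methoxyphenyl]-3,4-dimethyloxolan-2-one, via lithium enolate 14 (not isolated)
Conditions: LiN(SiMe3)2 (1.1 eq), THF, −78 °C; MeI (3 eq), −78 → −40 °C
Reagents that add atoms: iodomethane, CI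
Why: Lactone enolate alkylation takes place on the face opposite the cis-disposed C4 methyl and C5 aryl groups and sets C8 (3R) trans to the C8' methyl.

Step 10
Reactants: 15 dimethyl lactone
Product: 16 (3R,4R,5S)-5-[4-(benzyloxy)-3-methoxyphenyl]-3,4-dimethyloxolan-2-ol (both anomers)
Conditions: i-Bu2AlH (1.2 eq), CH2Cl2, −78 °C; MeOH, then aq. KNaC4H4O6
Reagents that add atoms: none
Why: Partial reduction of a lactone with i-Bu2AlH stops at the lactol because the aluminium hemiacetal is stable at −78 °C.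

Step 11
Reactants: 16 lactol
Product: 17 (3R,4R,5S)-2-(benzenesulfonyl)-5-[4-(benzyloxy)-3-methoxyphenyl]-3,4-dimethyloxolane (both C2 epimers)
Conditions: PhSO2H (3 eq), CaCl2 (3 eq), CH2Cl2, rt
Reagents that add atoms: benzenesulfinic acid, OS(=O)c1ccccc1
Why: Acid-mediated anomeric substitution traps the oxocarbenium ion with sulfinate as the S-bound sulfone, with CaCl2 removing the water.

Step 12
Reactants: 18 4-bromo-1,2-dimethoxybenzene
Product: 19 (3,4-dimethoxyphenyl)magnesium bromide (titrated THF stock solution, kept under argon)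
Conditions: Mg turnings (1.2 eq), I2 (cat.), THF, 40 °C; titrated, ca. 0.8 M
Reagents that add atoms: magnesium, [Mg]
Why: Grignard reagent formation by insertion of magnesium into the aryl C–Br bond is clean for this electron-rich aryl bromide in THF and creates no stereocentre.

Step 13
Reactants: 17 2-sulfonyloxolane; 19 (3,4-dimethoxyphenyl)magnesium bromide
Product: 21 (2S,3R,4R,5S)-2-[4-(benzyloxy)-3-methoxyphenyl]-5-(3,4-dimethoxyphenyl)-3,4-dimethyloxolane, via (3,4-dimethoxyphenyl)zinc bromide 20 (not isolated)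
Conditions: 19 (3 eq, THF solution), ZnBr2 (3 eq), THF, 0 °C → rt, 1 h; then 17, THF, rt, 16 h
Reagents that add atoms: none
Why: SN1-type substitution of the sulfone by the arylzinc reagent, in which the aryl group attacks the envelope oxocarbenium ion from the inside face, anti to the C8' methyl and ring B and cis to the C8 methyl, and so sets C7 (S) and the cis,trans,cis oxolane.

Step 14
Reactants: 21 benzyl ether
Product: 22 4-[(2S,3R,4R,5S)-5-(3,4-dimethoxyphenyl)-3,4-dimethyloxolan-2-yl]-2-methoxyphenol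
Conditions: H2 (1 atm), 10% Pd/C, EtOAc, rt; stopped when 21 is consumed
Reagents that add atoms: none
Why: Hydrogenolysis of the aryl benzyl ether in a non-acidic solvent is much faster than cleavage of the hindered cyclic dibenzylic ether, so no stereocentre is affected.

Step 15
Reactants: 23 ethyl (2S)-2-hydroxypropanoate
Product: 24 ethyl (2S)-2-[(tert-butyldimethylsilyl)oxy]propanoate
Conditions: TBSCl (1.1 eq), imidazole (2 eq), CH2Cl2, 0 °C → rt
Reagents that add atoms: tert-butyldimethylsilyl chloride, CC(C)(C)[Si](C)(C)Cl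
Why: Standard silylation of the secondary alcohol, with the lactate stereocentre uninvolved.

Step 16
Reactants: 24 silyloxy ester
Product: 25 (2S)-2-[(tert-butyldimethylsilyl)oxy]-N-methoxy-N-methylpropanamide
Conditions: MeNHOMe·HCl (1.5 eq), i-PrMgCl (3 eq), THF, −20 → 0 °C
Reagents that add atoms: N,O-dimethylhydroxylamine hydrochloride, CNOC.Cl
Why: Aminolysis of the ester by the magnesium amide (Weinreb amide formation) is faster than α-deprotonation at −20 °C, so the stereocentre is kept.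

Step 17
Reactants: 25 Weinreb amide; 19 (3,4-dimethoxyphenyl)magnesium bromide
Product: 26 (2S)-2-[(tert-butyldimethylsilyl)oxy]-1-(3,4-dimethoxyphenyl)propan-1-one
Conditions: 19 (1.5 eq, THF solution), THF, 0 °C → rt; aq. NH4Cl
Reagents that add atoms: none
Why: Weinreb ketone synthesis, in which the chelated tetrahedral adduct prevents over-addition and enolisation and the ketone is released only on work-up.

Step 18
Reactants: 26 silyloxy ketone
Product: 27 (2S)-1-(3,4-dimethoxyphenyl)-2-hydroxypropan-1-one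
Conditions: 48% aq. HF, MeCN, 0 °C → rt
Reagents that add atoms: none
Why: Acidic fluoride desilylation avoids the basic conditions that would racemise or rearrange the α-hydroxy ketone.

Step 19
Reactants: 27 α-hydroxy ketone
Product: 28 (2S)-1-(3,4-dimethoxyphenyl)-1-oxopropan-2-yl 4-methylbenzenesulfonate
Conditions: TsCl (1.3 eq), Et3N (1.5 eq), DMAP (0.1 eq), CH2Cl2, 0 °C
Reagents that add atoms: 4-methylbenzenesulfonyl chloride, Cc1ccc(cc1)S(Cl)(=O)=O
Why: O-Sulfonylation takes place at oxygen, so the configuration at carbon is retained.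

Step 20
Reactants: 22 phenol; 28 α-tosyloxy ketone
Product: 29 (2R)-1-(3,4-dimethoxyphenyl)-2-{4-[(2S,3R,4R,5S)-5-(3,4-dimethoxyphenyl)-3,4-dimethyloxolan-2-yl]-2-methoxyphenoxy}propan-1-one
Conditions: BEMP (2-tert-butylimino-2-diethylamino-1,3-dimethylperhydro-1,3,2-diazaphosphorine, 1.1 eq), 28 (1.3 eq), CH2Cl2, rt
Reagents that add atoms: none
Why: SN2 displacement of the carbonyl-activated secondary tosylate by the phenoxide, formed with a non-nucleophilic phosphazene base, proceeds with clean inversion (S → R) and sets C8''.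

Step 21
Reactants: 29 α-aryloxy ketone
Product: 30 (1R,2R)-1-(3,4-dimethoxyphenyl)-2-{4-[(2S,3R,4R,5S)-5-(3,4-dimethoxyphenyl)-3,4-dimethyloxolan-2-yl]-2-methoxyphenoxy}propan-1-ol
Conditions: quaternary ammonium polystyrene resin in its borohydride form (resin–NMe3+ BH4−, excess), MeOH, 0 °C → rt
Reagents that add atoms: none
Why: Non-chelating borohydride reduction follows the polar Felkin–Anh model, with hydride delivered anti to the C8''–OAr bond past the small hydrogen, and gives the threo (1R,2R) alcohol.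

## Compound list

1 | (4S)-4-benzyl-3-propanoyl-1,3-oxazolidin-2-one | CCC(=O)N1[C@@H](Cc2ccccc2)COC1=O | starting material
2 | 4-(benzyloxy)-3-methoxybenzaldehyde | COc1cc(C=O)ccc1OCc1ccccc1 | starting material
3 | (4S)-4-benzyl-3-[(1Z)-1-(dibutylboranyloxy)prop-1-en-1-yl]-1,3-oxazolidin-2-one (boron Z-enolate of 1) | C/C=C(\OB(CCCC)CCCC)N1[C@@H](Cc2ccccc2)COC1=O | intermediate (not isolated)
4 | (4S)-4-benzyl-3-[(2S,3S)-3-[4-(benzyloxy)-3-methoxyphenyl]-3-hydroxy-2-methylpropanoyl]-1,3-oxazolidin-2-one | COc1cc(ccc1OCc2ccccc2)[C@@H](O)[C@H](C)C(=O)N3[C@@H](Cc4ccccc4)COC3=O | intermediate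
5 | (4S)-4-benzyl-3-[(2S,3S)-3-[4-(benzyloxy)-3-methoxyphenyl]-3-[(tert-butyldimethylsilyl)oxy]-2-methylpropanoyl]-1,3-oxazolidin-2-one | COc1cc(ccc1OCc2ccccc2)[C@@H](O[Si](C)(C)C(C)(C)C)[C@H](C)C(=O)N3[C@@H](Cc4ccccc4)COC3=O | intermediate
6 | (2R,3S)-3-[4-(benzyloxy)-3-methoxyphenyl]-3-[(tert-butyldimethylsilyl)oxy]-2-methylpropan-1-ol | COc1cc(ccc1OCc2ccccc2)[C@@H](O[Si](C)(C)C(C)(C)C)[C@H](C)CO | intermediate
7 | (2S,3S)-3-[4-(benzyloxy)-3-methoxyphenyl]-3-[(tert-butyldimethylsilyl)oxy]-2-methylpropanal | COc1cc(ccc1OCc2ccccc2)[C@@H](O[Si](C)(C)C(C)(C)C)[C@H](C)C=O | intermediate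
8 | {[(1S,2R)-1-[4-(benzyloxy)-3-methoxyphenyl]-2-methylbut-3-en-1-yl]oxy}(tert-butyl)dimethylsilane | COc1cc(ccc1OCc2ccccc2)[C@@H](O[Si](C)(C)C(C)(C)C)[C@H](C)C=C | intermediate
9 | 9-[(3R,4S)-4-[4-(benzyloxy)-3-methoxyphenyl]-4-[(tert-butyldimethylsilyl)oxy]-3-methylbutyl]-9-borabicyclo[3.3.1]nonane | COc1cc(ccc1OCc2ccccc2)[C@@H](O[Si](C)(C)C(C)(C)C)[C@H](C)CCB3C4CCCC3CCC4 | intermediate (not isolated)
10 | (3R,4S)-4-[4-(benzyloxy)-3-methoxyphenyl]-4-[(tert-butyldimethylsilyl)oxy]-3-methylbutan-1-ol | COc1cc(ccc1OCc2ccccc2)[C@@H](O[Si](C)(C)C(C)(C)C)[C@H](C)CCO | intermediate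
11 | (1S,2R)-1-[4-(benzyloxy)-3-methoxyphenyl]-2-methylbutane-1,4-diol | COc1cc(ccc1OCc2ccccc2)[C@@H](O)[C@H](C)CCO | intermediate
12 | (4R,5S)-5-[4-(benzyloxy)-3-methoxyphenyl]-4-methyloxolan-2-ol (lactol, both anomers) | COc1cc(ccc1OCc2ccccc2)[C@H]3OC(O)C[C@H]3C | intermediate (not isolated)
13 | (4R,5S)-5-[4-(benzyloxy)-3-methoxyphenyl]-4-methyloxolan-2-one | COc1cc(ccc1OCc2ccccc2)[C@H]3OC(=O)C[C@H]3C | intermediate
14 | lithium (4R,5S)-5-[4-(benzyloxy)-3-methoxyphenyl]-4-methyl-4,5-dihydrofuran-2-olate (enolate of 13) | COc1cc(ccc1OCc2ccccc2)[C@H]3OC(O[Li])=C[C@H]3C | intermediate (not isolated)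
15 | (3R,4R,5S)-5-[4-(benzyloxy)-3-methoxyphenyl]-3,4-dimethyloxolan-2-one | COc1cc(ccc1OCc2ccccc2)[C@H]3OC(=O)[C@H](C)[C@H]3C | intermediate
16 | (3R,4R,5S)-5-[4-(benzyloxy)-3-methoxyphenyl]-3,4-dimethyloxolan-2-ol (both anomers) | COc1cc(ccc1OCc2ccccc2)[C@H]3OC(O)[C@H](C)[C@H]3C | intermediate
17 | (3R,4R,5S)-2-(benzenesulfonyl)-5-[4-(benzyloxy)-3-methoxyphenyl]-3,4-dimethyloxolane (both C2 epimers) | COc1cc(ccc1OCc2ccccc2)[C@H]3OC(S(=O)(=O)c4ccccc4)[C@H](C)[C@H]3C | intermediate
18 | 4-bromo-1,2-dimethoxybenzene | COc1ccc(Br)cc1OC | starting material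
19 | (3,4-dimethoxyphenyl)magnesium bromide (THF stock solution) | COc1ccc([Mg]Br)cc1OC | intermediate
20 | (3,4-dimethoxyphenyl)zinc bromide | COc1ccc([Zn]Br)cc1OC | intermediate (not isolated)
21 | (2S,3R,4R,5S)-2-[4-(benzyloxy)-3-methoxyphenyl]-5-(3,4-dimethoxyphenyl)-3,4-dimethyloxolane | COc1cc(ccc1OCc2ccccc2)[C@H]3O[C@H](c4ccc(OC)c(OC)c4)[C@H](C)[C@H]3C | intermediate
22 | 4-[(2S,3R,4R,5S)-5-(3,4-dimethoxyphenyl)-3,4-dimethyloxolan-2-yl]-2-methoxyphenol | COc1cc(ccc1O)[C@H]2O[C@H](c3ccc(OC)c(OC)c3)[C@H](C)[C@H]2C | intermediate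
23 | ethyl (2S)-2-hydroxypropanoate (ethyl (S)-lactate) | CCOC(=O)[C@H](C)O | starting material
24 | ethyl (2S)-2-[(tert-butyldimethylsilyl)oxy]propanoate | CCOC(=O)[C@H](C)O[Si](C)(C)C(C)(C)C | intermediate
25 | (2S)-2-[(tert-butyldimethylsilyl)oxy]-N-methoxy-N-methylpropanamide | CON(C)C(=O)[C@H](C)O[Si](C)(C)C(C)(C)C | intermediate
26 | (2S)-2-[(tert-butyldimethylsilyl)oxy]-1-(3,4-dimethoxyphenyl)propan-1-one | COc1ccc(cc1OC)C(=O)[C@H](C)O[Si](C)(C)C(C)(C)C | intermediate
27 | (2S)-1-(3,4-dimethoxyphenyl)-2-hydroxypropan-1-one | COc1ccc(cc1OC)C(=O)[C@H](C)O | intermediate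
28 | (2S)-1-(3,4-dimethoxyphenyl)-1-oxopropan-2-yl 4-methylbenzenesulfonate | COc1ccc(cc1OC)C(=O)[C@H](C)OS(=O)(=O)c2ccc(C)cc2 | intermediate
29 | (2R)-1-(3,4-dimethoxyphenyl)-2-{4-[(2S,3R,4R,5S)-5-(3,4-dimethoxyphenyl)-3,4-dimethyloxolan-2-yl]-2-methoxyphenoxy}propan-1-one | COc1ccc(cc1OC)C(=O)[C@@H](C)Oc2ccc(cc2OC)[C@H]3O[C@H](c4ccc(OC)c(OC)c4)[C@H](C)[C@H]3C | intermediate
30 | (1R,2R)-1-(3,4-dimethoxyphenyl)-2-{4-[(2S,3R,4R,5S)-5-(3,4-dimethoxyphenyl)-3,4-dimethyloxolan-2-yl]-2-methoxyphenoxy}propan-1-ol (CNP0286615.1) | COc1ccc([C@@H](O)[C@@H](C)Oc2ccc([C@H]3O[C@H](c4ccc(OC)c(OC)c4)[C@H](C)[C@H]3C)cc2OC)cc1OC | target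

## Step count and risks

Total step count: 21. Longest linear sequence: 15 steps (steps 1–11, then 13, 14, 20 and 21). Grignard reagent 19 is made in one side step (step 12) and feeds steps 13 and 17; the tosylate 28 is made in a 5-step side sequence (steps 15–19).

Steps most likely to fail:

1. Step 13 (arylzinc coupling with the sulfone). The risks are loss of sulfinic acid to a dihydrofuran and a modest ratio at C7.

2. Step 20 (base-mediated etherification). The risks are racemisation or elimination of tosylate 28 and epimerisation of ketone 29 by the phenoxide. The fallback sets out from phenol 22 and ethyl (S)-lactate 23 and builds the ketone after the ether bond. A Mitsunobu reaction (PPh3, DIAD, THF, 0 °C → rt) gives, with inversion and without added base, ethyl (2R)-2-{4-[(2S,3R,4R,5S)-5-(3,4-dimethoxyphenyl)-3,4-dimethyloxolan-2-yl]-2-methoxyphenoxy}propanoate F1. MeNHOMe·HCl and i-PrMgCl at −20 °C convert F1 into (2R)-N-methoxy-N-methyl-2-{4-[(2S,3R,4R,5S)-5-(3,4-dimethoxyphenyl)-3,4-dimethyloxolan-2-yl]-2-methoxyphenoxy}propanamide F2. Addition of Grignard reagent 19 (the stock solution from step 12) to F2 gives the ketone, and the fallback comes back to the route at 29.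

3. Step 21 (diastereoselectivity of the ketone reduction). The risk is an insufficient threo:erythro ratio. The fallback sets out from ketone 29 and reaches the threo alcohol by chelation-controlled reduction followed by inversion. Zn(BH4)2 in Et2O at −20 °C reduces through the zinc chelate to the erythro alcohol (1S,2R)-1-(3,4-dimethoxyphenyl)-2-{4-[(2S,3R,4R,5S)-5-(3,4-dimethoxyphenyl)-3,4-dimethyloxolan-2-yl]-2-methoxyphenoxy}propan-1-ol F3. Mitsunobu esterification of F3 with 4-nitrobenzoic acid (PPh3, DIAD, THF, 0 °C) inverts C7'' and gives (1R,2R)-1-(3,4-dimethoxyphenyl)-2-{4-[(2S,3R,4R,5S)-5-(3,4-dimethoxyphenyl)-3,4-dimethyloxolan-2-yl]-2-methoxyphenoxy}propyl 4-nitrobenzoate F4. Methanolysis of F4 (K2CO3, MeOH, rt) releases the alcohol, and the fallback comes back to the route at 30.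

Further compounds
F1 | step 20 | ethyl (2R)-2-{4-[(2S,3R,4R,5S)-5-(3,4-dimethoxyphenyl)-3,4-dimethyloxolan-2-yl]-2-methoxyphenoxy}propanoate | CCOC(=O)[C@@H](C)Oc1ccc(cc1OC)[C@H]2O[C@H](c3ccc(OC)c(OC)c3)[C@H](C)[C@H]2C
F2 | step 20 | (2R)-N-methoxy-N-methyl-2-{4-[(2S,3R,4R,5S)-5-(3,4-dimethoxyphenyl)-3,4-dimethyloxolan-2-yl]-2-methoxyphenoxy}propanamide | CON(C)C(=O)[C@@H](C)Oc1ccc(cc1OC)[C@H]2O[C@H](c3ccc(OC)c(OC)c3)[C@H](C)[C@H]2C
F3 | step 21 | (1S,2R)-1-(3,4-dimethoxyphenyl)-2-{4-[(2S,3R,4R,5S)-5-(3,4-dimethoxyphenyl)-3,4-dimethyloxolan-2-yl]-2-methoxyphenoxy}propan-1-ol | COc1ccc(cc1OC)[C@H](O)[C@@H](C)Oc2ccc(cc2OC)[C@H]3O[C@H](c4ccc(OC)c(OC)c4)[C@H](C)[C@H]3C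
F4 | step 21 | (1R,2R)-1-(3,4-dimethoxyphenyl)-2-{4-[(2S,3R,4R,5S)-5-(3,4-dimethoxyphenyl)-3,4-dimethyloxolan-2-yl]-2-methoxyphenoxy}propyl 4-nitrobenzoate | COc1ccc(cc1OC)[C@@H](OC(=O)c5ccc(cc5)[N+](=O)[O-])[C@@H](C)Oc2ccc(cc2OC)[C@H]3O[C@H](c4ccc(OC)c(OC)c4)[C@H](C)[C@H]3C
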